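(The data were generated by integration on assumed constants; scatter was added.)

The ratio to watch is 0.261, the flask's poison share: impurity charged over free catalyst charged. Saturday's run stands at 0.521, Monday's at 0.130 and Wednesday's at 0.393.

the same everywhere: free catalyst 0.1 mol%
- Saturday's: left-handed substrate 14 mM; right-handed substrate 14 mM; reagent 2.2 equiv (fed, over 50 s); impurity 7.3 µM; run made earlier
- Monday's: left-handed substrate 56 mM; right-handed substrate 56 mM; reagent 2.2 equiv (fed, over 50 s); impurity 7.3 µM; run made earlier
- Wednesday's: left-handed substrate 28 mM; right-handed substrate 28 mM; reagent 2.2 equiv (fed, over 50 s); impurity 11 µM; run made earlier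
- flask: left-handed substrate 28 mM; right-handed substrate 28 mM; reagent 2.20 equiv (fed, over 50 s); impurity 7.3 µM; time 8.0 min

- Saturday's (time / min: left-handed product / %): 2.00: 4.6; 2.50: 4.8; 3.00: 5.5; 4.00: 7.4; 5.00: 11.4
- Monday's (time / min: left-handed product / %): 2.00: 36.1; 2.50: 40.5; 3.00: 43.4; 4.00: 47.4; 5.00: 49.4
- Wednesday's (time / min: left-handed product / %): 2.00: 16.6; 2.50: 19.2; 3.00: 23.1; 4.00: 26.4; 5.00: 30.3

(each reading ± 1 percentage point)

1. when, up to 8.0 min, the flask holds most left-handed product
2. the amount of left-handed product, in percent of the left-handed substrate and right-handed substrate together charged, at that time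
3. the first time at which left-handed product reaches 19%, in the same percent, in min

- free catalyst is single-handed; left-handed substrate and right-handed substrate are mirror images of each other, charged as a racemate, each of them at the stated concentration

A bench rule says that a trace impurity takes free catalyst one for one, which leaves a working fraction of one minus the poison share. Wednesday's run differs from the flask in its impurity, so the flask should run faster than Wednesday's run by the ratio of the working fractions:

speed ratio = (one − flask's share) / (one − Wednesday's share) = 1.22

Wednesday's run read 19.2% at 2.50 min, close to the asked amount, though that reading carries a scatter of 1 percentage point. A first round divides the time by the speed ratio: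

first round: 2.05 min

But reagent enters over 50 s, so the second round starts the clock at mid-feed and scales what follows:

second round: 2.13 min

The rule has a border. The subtraction means something while the share stays below 1, and the flask, at 0.261, is inside it.

The forecast gives 8 min (7 min to 8 min), 41% (36% to 46%) and 2.1 min (1.6 min to 2.5 min), on the grounds that “there is more free catalyst”.

The flask holds most left-handed product at 8.00 min, with 37.6%, and reaches the asked amount at 2.28 min.

    reagent + free catalyst + left-handed substrate → free catalyst + left-handed product (k = 9040 M⁻² s⁻¹)
    reagent + free catalyst + right-handed substrate → free catalyst + right-handed product (k = 4460 M⁻² s⁻¹)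
    left-handed substrate ⇌ right-handed substrate (k = 0.0242 s⁻¹)
    2 free catalyst ⇌ resting dimer, settled at all times (K = 53500 M⁻¹)
    2 free catalyst → spent catalyst A (k = 307 M⁻¹ s⁻¹)
    free catalyst + impurity → spent catalyst B (k = 49800 M⁻¹ s⁻¹)

In the flask, spent catalyst B stands at 26.1% of the catalyst charged at 0.833 min and still at 26.1% at 8.00 min, against a poison share of 0.261, while impurity, the limiting reagent of that side step, is at 0% of its own charge at 0.833 min. A neighbour flask, the same but for 0.029 mM of impurity, has a poison share of 1.04, past the border. At 8.00 min that neighbour flask holds spent catalyst B at 99.4% and free catalyst at 0% of the catalyst charged, impurity at 4.03% of its own charge, and left-handed product at 0.343%.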